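Its constants stand for no real mixture; no experiment stands behind them.

Divide before you integrate.

| flask | substrate | partner | time | remark |
|---|---|---|---|---|
| Monday's | 0.026 M | 0.0234 M | 80 min | a closed flask charged with all of it at once and left for 80 min |
| Sunday's | 0.026 M (fed, over 64.0 min) | 0.0234 M | 80 min | a stirred flask in which substrate is dosed at a steady rate over 64.0 min without added volume, worked up at 80 min |
| Thursday's | 0.026 M | 0.0234 M |  | a single well-mixed tank run continuously and read at steady state, 80 min in it on average |
| Friday's | 0.026 M | 0.0234 M (fed, over 64.0 min) | 80 min | all but partner at the start; partner goes in evenly over 64.0 min, the run ends at 80 min |

    substrate + partner ⇌ intermediate (K1 = 20.3 M⁻¹, k1 = 2.41 M⁻¹ s⁻¹)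
    substrate → side product (k2 = 0.00547 s⁻¹)
    substrate + partner → target (k3 = 0.0847 M⁻¹ s⁻¹)
    intermediate → target (k4 = 0.00432 s⁻¹)

- the set-up with the highest amount of target at the outlet or at the end, in percent of the substrate put in ("none" if the first two lie within 2 percentage points) (Monday's / Sunday's / Thursday's / Friday's / none)
- amount of target at the outlet or at the end, in percent of the substrate put in, Monday's
- amount of target at the outlet or at the end, in percent of the substrate put in, Sunday's
- amount of target at the outlet or at the end, in percent of the substrate put in, Thursday's
- amount of target at the outlet or at the end, in percent of the substrate put in, Friday's

- the stated concentrations are those of everything mixed, before any reaction; amounts are the same in each set-up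
- the feed brings no volume worth counting
- run time (Monday's): 80 min

Substrate has two exits. Its rate to side product goes with substrate, and its rate to target, direct or through the intermediate, goes with substrate times free partner. Divide one by the other, and substrate and time drop out, leaving a level of partner.

You may object that the intermediate is a pool that need not follow substrate. But it falls back at 0.119 s⁻¹ and goes on at 0.00432 s⁻¹, which gives it a mean life of 0.135 min, shorter than the 3.05 min mean life of substrate against side product, so I take it as keeping step. The level is then 0.0323 M. Call it the break-even partner, the free partner at which substrate leaves for target as fast as for side product; it is the inverse of a selectivity factor. At any free partner, the share of substrate reaching target is partner over partner plus break-even.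

Take Sunday's, where partner is all present at the start: the charged level gives 42.0%. That cannot last, since each target takes one partner, which would leave 0.0125 M. The mean of start and end, 0.0179 M, gives 35.7%, and a second pass gives 36.7%, which I commit to.

On Friday's, substrate's mean life against side product, 3.05 min, is shorter than the 64.0 min feed. Target is therefore roughly the partner delivered in one such life over the break-even, 3.45%. But bound partner is not free: at the start, free partner is divided by 1.53, giving 2.26%. I expect Friday's between these two figures. My reckoning stops at these two flasks.

The forecast gives 33.2%, 36.2%, 31.2% and 2.6% for Monday's, Sunday's, Thursday's and Friday's, and names Sunday's, holding that “dosing keeps partner in excess”. Its Sunday's figure lies below mine by 0.50 percentage points.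

The simulation gives 33.2%, 35.9%, 30.9% and 2.49% in that order, so Sunday's leads Monday's by 2.7 points, and the forecast stands. In Sunday's, while the feed ran, substrate stood at 3.09% at 40.0 min and 3.30% at 64.0 min as partner fell from 74.0% to 60.6% of its charge. After the feed, the remaining substrate fell to 0.00905% by 80.0 min. The mean of charged and final partner on Sunday's, 0.0187 M, gives 36.7% by the break-even. For the neighbour like Friday's with 0.094 M of partner, the divided reckoning gives 9.07%, and that flask ended at 8.67%.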